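Slowness is what two chemists dispute over east and south-east. The clock holder says a flask gets as far as its half-lives allow. The split holder says each unit of G is committed to E or D early.

| flask | G | temperature | remark | time |
|---|---|---|---|---|
| larch | 11 mM | 56 °C | run made earlier |  |
| maple | 24 mM | 70 °C | run made earlier |  |
| east | 16 mM | 50 °C |  | 6.0 h |
| south-east | 16 mM | 75 °C |  | 6.0 h |

larch run (percent of the G charged)

| time / h | G / % | D / % | X / % | E / % |
|---|---|---|---|---|
| 0.833 | 22 | 25 | 0 | 33 |
| 2.00 | 10 | 42 | 2 | 45 |
| 4.00 | 0 | 42 | 4 | 50 |
| 6.00 | 3 | 45 | 4 | 50 |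

maple run (percent of the G charged)

| time / min | G / % | D / % | X / % | E / % |
|---|---|---|---|---|
| 12.0 | 15 | 23 | 7 | 43 |
| 20.0 | 9 | 24 | 8 | 50 |
| 60.0 | 3 | 30 | 8 | 57 |
| 120 | 0 | 35 | 6 | 59 |

(scatter of a reading: 2 percentage points)

- percent here means G units held: one L or E counts as two
- percent here means G units held: one X counts as three
- what was read earlier has a scatter of 2 percentage points, one standard deviation
- on the list of suspects stand: G -> D; 2 G -> L; G + L -> X; L -> E; G <-> Z
- a reading of G is of its free form alone

- which of these there is most of at the end, counted by the G in it, east (X / E / G / D)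
- which of these there is most of at the end, counted by the G in it, south-east (X / E / G / D)
- amount of the one of these that there is most of at the end, in percent of the G charged, east
- amount of the one of these that there is most of at the end, in percent of the G charged, south-east

Both use τ, the half-life of free G late in a run, taken as pseudo-first-order. Larch falls from 22% to 10% between 0.833 h and 2.00 h, so τ = 1.03 h. Maple falls from 15% to 9% between 12.0 min and 20.0 min, so τ = 10.9 min. These are rough readings, and the charges differ. A straight line of ln τ against temperature gives 2.16 h for east and 5.84 min for south-east. Asked time over τ is then 2.78 in east and 61.6 in south-east: this is n, the count of half-lives.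

So the dispute is over east. For east, the clock holder reckons 14.6% of G still free and scales the E of larch's last reading to 42.7%. The split holder answers that larch read E at 45% of the G charged after a count of 1.94, against 50% at its last reading, and east's count is larger. I side with the split holder: my count gives no amount, but it puts east beyond the point where larch gave that reading.

The forecast, on that side, has E ahead in east at 55% and E ahead in south-east at 50%, the latter being “a close call, but E stays ahead”.

The flask gives E at 55.2% in east, with D at 33.1%, and E at 51.1% in south-east, with D at 44.1%. The clock view has its region in east stopped at 2.90 h, a count of 1.34, where E has moved by 6 points.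

    G → D (k = 1.15 × 10⁻⁴ s⁻¹, Ea = 96.0 kJ mol⁻¹)
    2 G → L (k = 0.0228 M⁻¹ s⁻¹, Ea = 77.0 kJ mol⁻¹)
    G + L → X (k = 0.00732 M⁻¹ s⁻¹, Ea = 79.0 kJ mol⁻¹)
    L → E (k = 3.41 × 10⁻⁴ s⁻¹, Ea = 96.0 kJ mol⁻¹)
    G ⇌ Z (K = 0.490, k = 4.17 × 10⁻⁴ s⁻¹, Ea = 102 kJ mol⁻¹, ΔH = −34.0 kJ mol⁻¹)
    (constants at 50 °C)

East's free G went from 8.18% at 3.00 h to 2.88% at 6.00 h, a half-life of 1.99 h and a count of 3.01 against the reckoned 2.78, while E rose from 49.7% to 55.2% and D from 26.9% to 33.1%. The slowest mode of the whole south-east flask, as it stands at 6.00 h, has a half-life of 0.155 h, which gives a count of 38.7 against the reckoned 61.6 for free G, and the same flask charged with 9.6 mM of G ends with G at 0%, D at 55.2% and E at 42.0%.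

The runs are calculated from invented constants; scatter was added.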